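**Frozen shape.** If temperature changes the speed of this flask's clock and not the shape of its product curve, then Monday's and Wednesday's flasks are known curves read at rescaled times. The shape is frozen here by assumption, and the charge is taken to leave it unchanged.

| flask | substrate | temperature | remark | time |
|---|---|---|---|---|
| east | 0.42 M | 35 °C | run made earlier |  |
| north-west | 0.66 M | 57 °C | run made earlier |  |
| Wednesday's | 0.30 M | 65 °C |  | 6.0 h |
| Monday's | 0.30 M | 25 °C |  | 25 h |

| run | time / h | product / % |
|---|---|---|
| east | 1.33 | 3.1 |
| east | 3.00 | 18.1 |
| east | 6.00 | 44.2 |
| east | 15.0 | 77.0 |
| north-west | 0.417 | 42.7 |
| north-west | 1.00 | 90.5 |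
| north-west | 2.00 | 99.1 |
| north-west | 5.00 | 99.6 |

(scatter of a reading: 1 percentage point)

- the earlier runs were read with a standard deviation of 1 percentage point
- on the list of suspects stand: substrate -> intermediate A; intermediate A -> intermediate B; intermediate B -> product; substrate <-> dormant form

* which of the two ends with the higher amount of product, in percent of the substrate charged ("neither" if they lie within 2 percentage points) (Wednesday's / Monday's / neither)
* product at the end, in percent of the substrate charged, Wednesday's
* product at the end, in percent of the substrate charged, Monday's

**Clock energy.** The east run reads 44.2% at 6.00 h and the north-west run reads 42.7% at 0.417 h. These levels are close, so the clock ratio between the two runs reads 14.4. That ratio gives 103 kJ/mol: the clock energy, the energy that converts a temperature change into a ratio of times through the Arrhenius form, an apparent activation energy.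

**Two extremes.** At east speed, Monday's 25 h lies later than the last east reading, so c(product) stands above 77.0%. Slowed by the full clock ratio, Monday's flask reaches 1.74 h on the east curve, between the readings 3.1% and 18.1%.

**The reckoning.** The clock energy makes Monday's clock 3.83 times slower than the east one, which lies between the extremes. Monday's flask therefore stands at 6.53 h on the east curve. The last two east readings show the remainder falling at 0.0985 /h, which gives 47.1% for Monday's flask. Wednesday's clock runs 2.42 times faster than the north-west one, so its 6.0 h equals 14.5 h on that curve, later than the 5.00 h reading of 99.6%.

**The result.** The forecast, lower than this reckoning for Monday's flask, names Wednesday's with 99.5% (96% to 100%) against 40% (22% to 58%), "allowing for the lag and any dormant form favoured in the cold". The simulation gives Wednesday's, with 100% for Wednesday's flask and 45.5% for Monday's.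

    substrate → intermediate A (k = 0.00400 /min, Ea = 93.0 kJ/mol)
    intermediate A → intermediate B (k = 0.00360 /min, Ea = 84.0 kJ/mol)
    intermediate B → product (k = 0.00130 /min, Ea = 108 kJ/mol)
    substrate ⇌ dormant form (K = 13.0, k = 0.00270 /min, Ea = 86.0 kJ/mol, ΔH = −80.0 kJ/mol)
    (constants at 25 °C)

**Neighbour flask.** Monday's flask ends 1.6 percentage points below its reckoned value. The neighbour is Wednesday's flask held at 40 °C for the same 6.0 h. The clock energy makes its clock 1.89 times faster than the east one. Its run lasts as long as the east run up to the 6.00 h reading, so it stands at 11.4 h on the east curve, and the same falling remainder gives 67.1%. The neighbour ends with 72.5% product, 5.4 points above that figure, and with 12.6% as dormant form.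

The earlier runs and the new flask were generated by integration with made-up constants; scatter was added.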